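**Plan**

1. Numbering: isochroman-1-one core C1 (carbonyl), O2, C3, C4, C4a, C5–C8, C8a, with ring A the benzene ring and ring B the lactone; side chain C1'–C11', carbinol at C6'.
2. Retrosynthesis: after the three protecting groups, ring B is cut at C8a–C1 and C1–O2 (CO taken out), leaving a homobenzylic alcohol. Then C4–C4a (aryl Grignard/epoxide), C1'–C2' (alkyl Grignard/epichlorohydrin) and C3'–C4' (acetylide/ethylene oxide) are cut.
3. Forward: the chain grows linearly from (S)-oct-1-yn-3-ol (C4'–C11') through ethylene oxide (C2', C3') and (R)-epichlorohydrin (C1', C3, C4). Ring A, bought as 5-bromoresorcinol, is joined at C4; ring B is the only ring made and closes in the carbonylation, followed by two deprotections.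
4. Enabling feature: the oxygens of ring A sit at C6 and C8, both meta to C4a, so in the arene that still lacks C1 the C–H bonds at C5 and C8a are related by local symmetry and whichever is carbonylated becomes C8a. The C3 hydroxyl is four atoms away (O, C3, C4, C4a, C8a), the span of a six-membered palladacycle.
5. Stereochemistry: C6' (S) comes from (S)-oct-1-yn-3-ol and C3 (R) from (R)-epichlorohydrin; every later step leaves the four bonds at both centres intact, and the key step creates no stereocentre.

Key step: step 9

Remark: (S)-oct-1-yn-3-ol and (R)-epichlorohydrin are assumed to be commercial in high enantiomeric purity, so the configurational purity of the target rests on these two reagents.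

**Route**

Step 1
Reactants: 1 (S)-oct-1-yn-3-ol
Product: 2 (3S)-3-(tert-butyldimethylsilyloxy)oct-1-yne
Conditions: TBSCl, imidazole, DMF, 0 °C to rt
Reagents that add atoms: tert-butyldimethylsilyl chloride (TBSCl), CC(C)(C)[Si](C)(C)Cl
Why: Standard silylation of a secondary propargylic alcohol with TBSCl and imidazole, in which the C–O bond at the stereocentre is not touched and the S configuration is kept.

Step 2
Reactants: 2 (3S)-3-(tert-butyldimethylsilyloxy)oct-1-yne; 3 ethylene oxide
Product: 5 (5S)-5-(tert-butyldimethylsilyloxy)dec-3-yn-1-ol, via lithium acetylide 4 (not isolated)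
Conditions: n-BuLi, THF, −78 °C; BF3·OEt2; then 3, −78 °C; H2O quench
Reagents that add atoms: none
Why: Deprotonation of the terminal alkyne followed by BF3-promoted alkynylation of ethylene oxide gives the homopropargylic alcohol, and the silyl ether tolerates BF3·OEt2 at −78 °C.

Step 3
Reactants: 5 (5S)-5-(tert-butyldimethylsilyloxy)dec-3-yn-1-ol
Product: 6 (5S)-5-(tert-butyldimethylsilyloxy)decan-1-ol
Conditions: H2 (1 atm), 10% Pd/C, EtOAc, rt
Reagents that add atoms: none
Why: Heterogeneous catalytic hydrogenation takes the alkyne to the alkane, and in a non-protic solvent the silyl ether and the stereocentre are left alone.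

Step 4
Reactants: 6 (5S)-5-(tert-butyldimethylsilyloxy)decan-1-ol
Product: 7 (5S)-1-bromo-5-(tert-butyldimethylsilyloxy)decane
Conditions: CBr4, PPh3, CH2Cl2, 0 °C
Reagents that add atoms: carbon tetrabromide, BrC(Br)(Br)Br
Why: The Appel reaction converts the primary alcohol into the bromide under nearly neutral conditions that a secondary TBS ether withstands.

Step 5
Reactants: 7 (5S)-1-bromo-5-(tert-butyldimethylsilyloxy)decane; 8 (R)-epichlorohydrin
Product: 10 (2R,8S)-8-(tert-butyldimethylsilyloxy)-1-chlorotridecan-2-ol, via alkylmagnesium bromide 9 (not isolated)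
Conditions: Mg, THF, 40 °C; then CuI (10 mol%), 8, THF, −40 to −20 °C; H2O quench
Reagents that add atoms: none
Why: Copper-catalysed Grignard opening of epichlorohydrin by SN2 attack at the unsubstituted ring carbon, not at the chloromethyl carbon, forms C1'–C2' and carries the configuration of 8 over unchanged, so the chlorohydrin is (2R).

Step 6
Reactants: 10 (2R,8S)-8-(tert-butyldimethylsilyloxy)-1-chlorotridecan-2-ol
Product: 11 (2R)-2-[(6S)-6-(tert-butyldimethylsilyloxy)undecyl]oxirane
Conditions: K2CO3, MeOH, rt
Reagents that add atoms: none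
Why: Intramolecular Williamson etherification (alkoxide displacing the primary chloride) closes the oxirane without breaking a bond at the stereocentre, giving the (R)-epoxide.

Step 7
Reactants: 12 5-bromoresorcinol
Product: 13 1,3-bis(benzyloxy)-5-bromobenzene
Conditions: BnBr, K2CO3, DMF, rt
Reagents that add atoms: benzyl bromide, BrCc1ccccc1
Why: Williamson O-benzylation of both phenols with benzyl bromide and K2CO3, to which the aryl bromide is inert.

Step 8
Reactants: 13 1,3-bis(benzyloxy)-5-bromobenzene; 11 (2R)-2-[(6S)-6-(tert-butyldimethylsilyloxy)undecyl]oxirane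
Product: 15 (2R,8S)-1-[3,5-bis(benzyloxy)phenyl]-8-(tert-butyldimethylsilyloxy)tridecan-2-ol, via arylmagnesium bromide 14 (not isolated)
Conditions: 13, Mg, THF, reflux; then CuI (10 mol%), 11, THF, −30 to 0 °C; H2O quench
Reagents that add atoms: none
Why: Copper-catalysed SN2 opening of the monosubstituted epoxide at its terminal carbon by the aryl Grignard reagent forms the C4–C4a bond and leaves the carbinol stereocentre (future C3, R) untouched.

Step 9
Reactants: 15 (2R,8S)-1-[3,5-bis(benzyloxy)phenyl]-8-(tert-butyldimethylsilyloxy)tridecan-2-ol; 16 carbon monoxide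
Product: 17 (3R)-6,8-bis(benzyloxy)-3-[(6S)-6-(tert-butyldimethylsilyloxy)undecyl]-3,4-dihydro-1H-isochromen-1-one
Conditions: Pd(OAc)2 (10 mol%), N-(menthyloxycarbonyl)-L-leucine (20 mol%), AgOAc (3 equiv), Li2CO3 (1 equiv), CO (1 atm), 1,2-dichloroethane, 110 °C
Reagents that add atoms: none
Why: Ligand exchange places the C3 oxygen of 15 on divalent palladium, and the carboxylate of the amino acid ligand then removes the neighbouring ortho hydrogen in a concerted metalation–deprotonation, so that the metal sits in a six-membered chelate made of Pd, O, C3, C4, C4a and the carbon that becomes C8a. Migratory insertion of CO into the aryl–palladium bond gives an acylpalladium alkoxide, and C(acyl)–O reductive elimination from it makes C8a–C1 and C1–O2 at once, which closes ring B as a six-membered lactone (formally a 6-exo-trig acyl substitution by the tethered oxygen); AgOAc then takes zerovalent palladium back to divalent palladium. The reaction type is the hydroxyl-directed ortho C–H carbonylation of 2-arylethanols to isochroman-1-ones under Pd(OAc)2 with a mono-N-protected amino acid, which is documented mainly for tertiary carbinols, so the secondary carbinol here is the more demanding member of a known substrate class. No stereocentre is formed: C3 (R) and C6' (S) arrive with 15 and no bond to either is broken. Site selectivity needs no control element beyond the substrate, because the two ortho C–H bonds are interchangeable by the local symmetry of ring A and the C–H bond between the two benzyloxy groups is out of reach of the chelated metal. The selectivity that does have to be won is chemoselectivity, carbonylation against β-hydride loss from the palladium alkoxide (ketone formation), and it rests on ligand-accelerated palladation of the electron-rich ring, on CO occupying the coordination site that β-hydride elimination needs, and on the inertness of the benzyl and silyl ethers toward these oxidising conditions.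

Step 10
Reactants: 17 (3R)-6,8-bis(benzyloxy)-3-[(6S)-6-(tert-butyldimethylsilyloxy)undecyl]-3,4-dihydro-1H-isochromen-1-one
Product: 18 (3R)-3-[(6S)-6-(tert-butyldimethylsilyloxy)undecyl]-6,8-dihydroxy-3,4-dihydro-1H-isochromen-1-one
Conditions: H2 (1 atm), 10% Pd/C, EtOAc, rt
Reagents that add atoms: none
Why: Catalytic hydrogenolysis cleaves the two aryl benzyl ethers, while the lactone C3–O bond is homobenzylic and not cleaved and the silyl ether survives in ethyl acetate.

Step 11
Reactants: 18 (3R)-3-[(6S)-6-(tert-butyldimethylsilyloxy)undecyl]-6,8-dihydroxy-3,4-dihydro-1H-isochromen-1-one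
Product: 19 (3R)-6,8-dihydroxy-3-[(6S)-6-hydroxyundecyl]-3,4-dihydro-1H-isochromen-1-one
Conditions: HF (48% aq.), MeCN, 0 °C to rt
Reagents that add atoms: none
Why: Fluoride-mediated cleavage of the secondary TBS ether with aqueous HF in acetonitrile, acidic conditions under which the lactone and the phenols are stable and neither stereocentre can epimerise.

**Compound list**

1 | (S)-oct-1-yn-3-ol | CCCCC[C@H](O)C#C | starting material
2 | (3S)-3-(tert-butyldimethylsilyloxy)oct-1-yne | CCCCC[C@H](O[Si](C)(C)C(C)(C)C)C#C | intermediate
3 | ethylene oxide (oxirane) | C1CO1 | starting material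
4 | lithium (3S)-3-(tert-butyldimethylsilyloxy)oct-1-yn-1-ide (lithium acetylide) | CCCCC[C@H](O[Si](C)(C)C(C)(C)C)C#C[Li] | intermediate
5 | (5S)-5-(tert-butyldimethylsilyloxy)dec-3-yn-1-ol | CCCCC[C@H](O[Si](C)(C)C(C)(C)C)C#CCCO | intermediate
6 | (5S)-5-(tert-butyldimethylsilyloxy)decan-1-ol | CCCCC[C@H](O[Si](C)(C)C(C)(C)C)CCCCO | intermediate
7 | (5S)-1-bromo-5-(tert-butyldimethylsilyloxy)decane | CCCCC[C@H](O[Si](C)(C)C(C)(C)C)CCCCBr | intermediate
8 | (R)-epichlorohydrin, (2R)-2-(chloromethyl)oxirane | ClC[C@H]1CO1 | starting material
9 | [(5S)-5-(tert-butyldimethylsilyloxy)decyl]magnesium bromide | CCCCC[C@H](O[Si](C)(C)C(C)(C)C)CCCC[Mg]Br | intermediate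
10 | (2R,8S)-8-(tert-butyldimethylsilyloxy)-1-chlorotridecan-2-ol | CCCCC[C@H](O[Si](C)(C)C(C)(C)C)CCCCC[C@@H](O)CCl | intermediate
11 | (2R)-2-[(6S)-6-(tert-butyldimethylsilyloxy)undecyl]oxirane | CCCCC[C@H](O[Si](C)(C)C(C)(C)C)CCCCC[C@@H]1CO1 | intermediate
12 | 5-bromoresorcinol (5-bromobenzene-1,3-diol) | Oc1cc(O)cc(Br)c1 | starting material
13 | 1,3-bis(benzyloxy)-5-bromobenzene | Brc1cc(OCc2ccccc2)cc(OCc2ccccc2)c1 | intermediate
14 | [3,5-bis(benzyloxy)phenyl]magnesium bromide | Br[Mg]c1cc(OCc2ccccc2)cc(OCc2ccccc2)c1 | intermediate
15 | (2R,8S)-1-[3,5-bis(benzyloxy)phenyl]-8-(tert-butyldimethylsilyloxy)tridecan-2-ol | CCCCC[C@H](O[Si](C)(C)C(C)(C)C)CCCCC[C@@H](O)Cc1cc(OCc2ccccc2)cc(OCc2ccccc2)c1 | intermediate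
16 | carbon monoxide | [C-]#[O+] | starting material
17 | (3R)-6,8-bis(benzyloxy)-3-[(6S)-6-(tert-butyldimethylsilyloxy)undecyl]-3,4-dihydro-1H-isochromen-1-one | CCCCC[C@H](O[Si](C)(C)C(C)(C)C)CCCCC[C@@H]1Cc2cc(OCc3ccccc3)cc(OCc3ccccc3)c2C(=O)O1 | intermediate
18 | (3R)-3-[(6S)-6-(tert-butyldimethylsilyloxy)undecyl]-6,8-dihydroxy-3,4-dihydro-1H-isochromen-1-one | CCCCC[C@H](O[Si](C)(C)C(C)(C)C)CCCCC[C@@H]1Cc2cc(O)cc(O)c2C(=O)O1 | intermediate
19 | (3R)-6,8-dihydroxy-3-[(6S)-6-hydroxyundecyl]-3,4-dihydro-1H-isochromen-1-one | CCCCC[C@H](O)CCCCC[C@@H]1Cc2cc(O)cc(O)c2C(=O)O1 | target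

**Step count**

Total steps: 11. Longest linear sequence: 10 steps (steps 1–6 and 8–11, from 1 to 19); step 7 is a one-step side branch.

**Steps most likely to fail**

Step 9. Oxidation of the secondary carbinol by β-hydride elimination from the palladium alkoxide may outpace C–H palladation at an ortho position that is flanked by a benzyloxy group, or CO may reduce the catalyst to palladium black before it turns over. The fallback replaces C–H activation by a halogen handle and makes the same two bonds. It sets out from 15. N-Bromosuccinimide in CH2Cl2 at 0 °C should brominate ring A ortho to the side chain and para to a benzyloxy group; the two such positions are equivalent and the position between the two oxygens is the more hindered one. This should give (2R,8S)-1-[3,5-bis(benzyloxy)-2-bromophenyl]-8-(tert-butyldimethylsilyloxy)tridecan-2-ol F1. Carbonylative lactonisation of F1 (Pd(OAc)2, 1,1'-bis(diphenylphosphino)ferrocene, Et3N, CO at 1 atm, DMF, 100 °C) proceeds by oxidative addition of zerovalent palladium to the C–Br bond, CO insertion and capture of the acyl group by the C3 hydroxyl, and comes back to the route at 17.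

Step 8. The aryl Grignard reagent may form sluggishly, or the magnesium halide in the mixture may open or rearrange the epoxide (bromohydrin or carbonyl formation) faster than the copper-mediated C–C bond formation, which would consume the advanced epoxide 11. The fallback lets the aryl group meet a cheap three-carbon unit first and moves the convergent bond to C1'–C2'. It sets out from 13 and from bromide 7. Arylmagnesium bromide 14 and commercial (S)-epichlorohydrin (CuI cat., THF, −40 °C) should give (2S)-1-[3,5-bis(benzyloxy)phenyl]-3-chloropropan-2-ol F2, and K2CO3 in MeOH should close it to (2S)-2-[3,5-bis(benzyloxy)benzyl]oxirane F3. Opening of F3 at its CH2 carbon by alkylmagnesium bromide 9 (from 7; CuI cat., THF, −30 °C) comes back to the route at 15, and steps 5 and 6 are then not needed.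

Step 5. Wurtz-type homocoupling may compete during formation of the Grignard reagent, or part of the nucleophile may attack the chloromethyl carbon of epichlorohydrin, which after ring closure delivers the epimeric oxirane and erodes configurational purity at the future C3. The fallback sets this stereocentre by a catalyst instead of the chiral pool. It sets out from 7. Alkylmagnesium bromide 9 is allylated (allyl bromide, CuI cat., THF, 0 °C) to (8S)-8-(tert-butyldimethylsilyloxy)tridec-1-ene F4. Epoxidation with mCPBA in CH2Cl2 gives 2-[(6S)-6-(tert-butyldimethylsilyloxy)undecyl]oxirane F5 as a mixture of the two oxirane epimers. Jacobsen hydrolytic kinetic resolution with the (R,R) enantiomer of (salen)Co(OAc) and 0.55 equiv of H2O is expected to hydrolyse the (2S) epimer to (2S,8S)-8-(tert-butyldimethylsilyloxy)tridecane-1,2-diol F6 and to leave the (2R)-epoxide, so the route is rejoined at 11; if the opposite epimer is consumed, the (S,S) catalyst is used instead.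

**Further compounds**

F1 | step 9 | (2R,8S)-1-[3,5-bis(benzyloxy)-2-bromophenyl]-8-(tert-butyldimethylsilyloxy)tridecan-2-ol | CCCCC[C@H](O[Si](C)(C)C(C)(C)C)CCCCC[C@@H](O)Cc1cc(OCc2ccccc2)cc(OCc2ccccc2)c1Br
F2 | step 8 | (2S)-1-[3,5-bis(benzyloxy)phenyl]-3-chloropropan-2-ol | ClC[C@@H](O)Cc1cc(OCc2ccccc2)cc(OCc2ccccc2)c1
F3 | step 8 | (2S)-2-[3,5-bis(benzyloxy)benzyl]oxirane | C1[C@@H](O1)Cc2cc(OCc3ccccc3)cc(OCc3ccccc3)c2
F4 | step 5 | (8S)-8-(tert-butyldimethylsilyloxy)tridec-1-ene | CCCCC[C@H](O[Si](C)(C)C(C)(C)C)CCCCCC=C
F5 | step 5 | 2-[(6S)-6-(tert-butyldimethylsilyloxy)undecyl]oxirane, mixture of epimers at the oxirane carbon | CCCCC[C@H](O[Si](C)(C)C(C)(C)C)CCCCCC1CO1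
F6 | step 5 | (2S,8S)-8-(tert-butyldimethylsilyloxy)tridecane-1,2-diol | CCCCC[C@H](O[Si](C)(C)C(C)(C)C)CCCCC[C@H](O)CO
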